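**Strategy.** Ring A is cut at two adjacent bonds, C5–O and C6–C(=O). Both come from one molecule of protected 4-hydroxyphenylacetic acid adding across a C5–C6 aryne of the fully substituted 2,2-dimethylchromene. The key step exploits the vicinal C5 hydroxyl/C6 acyl pair of ring A and the C7 methoxyl next to C6, which steers the carboxylate oxygen to C5 and leaves the carbanion at C6 to capture the acyl group. The precursor is the 5-triflyloxy-6-trimethylsilyl chromene carrying the C7 methoxyl and the C8 prenyl group. It is assembled from 5-methoxyresorcinol by chromenylation and two directed lithiations, and the acid-labile C6 silane is never exposed to protic acid.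

Key step: step 8

Assumption: in step 1 the condensation is taken to occur mainly at the resorcinol carbon between the two hydroxyls, the only position that leads to 4; the isomeric 7-hydroxy-5-methoxychromene is removed by chromatography.

Design remark: the C6 silicon has oxygen on both ortho carbons and on the para carbon and is lost by ipso-protonation in protic acid. The C5 MOM ether is therefore removed with a buffered silyl triflate (step 5), and protic acid is used only after the silicon has gone (step 9). The target has no stereocentre.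

**Step 1**
Reactants: 1 5-methoxyresorcinol; 2 3-methylbut-2-enal
Product: 4 7-methoxy-2,2-dimethyl-2H-chromen-5-ol, via ortho-quinone methide dienone 3 (not isolated)
Conditions: ethylenediammonium diacetate (10 mol%), 2 (1.1 equiv), PhMe, reflux, Dean–Stark
Reagents that add atoms: none
Why: Amine-salt-catalysed Knoevenagel-type condensation at the ring carbon flanked by both hydroxyls gives dienone 3, which closes by oxa-6π electrocyclization (formal [3+3] chromenylation) to the 2,2-dimethylchromene.

**Step 2**
Reactants: 4 7-methoxy-2,2-dimethyl-2H-chromen-5-ol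
Product: 5 7-methoxy-5-(methoxymethoxy)-2,2-dimethyl-2H-chromene
Conditions: NaH, MOMCl, DMF, 0 °C to rt
Reagents that add atoms: chloromethyl methyl ether (MOMCl), COCCl
Why: Williamson-type O-alkylation of the sodium phenoxide installs the MOM group that will direct lithiation to C6.

**Step 3**
Reactants: 5 7-methoxy-5-(methoxymethoxy)-2,2-dimethyl-2H-chromene
Product: 7 [7-methoxy-5-(methoxymethoxy)-2,2-dimethyl-2H-chromen-6-yl]trimethylsilane, via C6-aryllithium 6 (not isolated)
Conditions: n-BuLi (1.2 equiv), THF, 0 °C; TMSCl, −78 °C to rt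
Reagents that add atoms: chlorotrimethylsilane (TMSCl), C[Si](C)(C)Cl
Why: Directed ortho-metalation, in which C6–H between the chelating OMOM group and the C7 methoxyl should be removed in preference to C8–H, followed by silylation of the aryllithium.

**Step 4**
Reactants: 7 [7-methoxy-5-(methoxymethoxy)-2,2-dimethyl-2H-chromen-6-yl]trimethylsilane; 8 prenyl bromide (1-bromo-3-methylbut-2-ene)
Product: 11 [7-methoxy-5-(methoxymethoxy)-2,2-dimethyl-8-(3-methylbut-2-enyl)-2H-chromen-6-yl]trimethylsilane, via C8-aryllithium 9 (not isolated), via C8-arylcopper 10 (not isolated)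
Conditions: s-BuLi (1.3 equiv), TMEDA, THF, −78 to −40 °C; CuBr·SMe2 (1.3 equiv), −78 to −40 °C; 8 (1.5 equiv), −78 to 0 °C
Reagents that add atoms: none
Why: A second directed ortho-metalation removes the only remaining ring hydrogen, C8–H between the C7 methoxyl and the ring oxygen O1, and after transmetalation to the monovalent arylcopper the allylic substitution on prenyl bromide should take the SN2 course at the unhindered CH2 terminus to give the linear prenyl group.

**Step 5**
Reactants: 11 [7-methoxy-5-(methoxymethoxy)-2,2-dimethyl-8-(3-methylbut-2-enyl)-2H-chromen-6-yl]trimethylsilane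
Product: 13 7-methoxy-2,2-dimethyl-8-(3-methylbut-2-enyl)-6-(trimethylsilyl)-2H-chromen-5-ol, via aryl trimethylsilyl ether 12 (not isolated)
Conditions: TMSOTf (2 equiv), 2,2′-bipyridyl (3 equiv), MeCN, 0 °C to rt; then H2O, rt
Reagents that add atoms: none
Why: Non-acidic MOM cleavage, in which TMSOTf buffered by 2,2′-bipyridyl exchanges the aromatic MOM ether for a trimethylsilyl ether that water then hydrolyses, so the protodesilylation-prone C6 silane, the chromene alkene and the prenyl group should stay untouched.

**Step 6**
Reactants: 13 7-methoxy-2,2-dimethyl-8-(3-methylbut-2-enyl)-6-(trimethylsilyl)-2H-chromen-5-ol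
Product: 14 7-methoxy-2,2-dimethyl-8-(3-methylbut-2-enyl)-6-(trimethylsilyl)-2H-chromen-5-yl trifluoromethanesulfonate
Conditions: KN(SiMe3)2 (1.2 equiv), THF, −78 °C; PhNTf2 (1.3 equiv), −78 °C to rt
Reagents that add atoms: N-phenylbis(trifluoromethanesulfonimide) (PhNTf2), O=S(=O)(N(c1ccccc1)S(=O)(=O)C(F)(F)F)C(F)(F)F
Why: O-sulfonylation of the potassium phenoxide with a neutral triflyl donor gives the ortho-silylaryl triflate (a Kobayashi-type aryne precursor) without generating triflic acid.

**Step 7**
Reactants: 15 4-hydroxyphenylacetic acid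
Product: 17 2-[4-(methoxymethoxy)phenyl]acetic acid, via bis-MOM derivative 16 (not isolated)
Conditions: MOMCl (2.5 equiv), i-Pr2NEt (3 equiv), CH2Cl2, 0 °C to rt; then LiOH, THF/MeOH/H2O, rt; 1 M HCl to pH 4, 0 °C
Reagents that add atoms: chloromethyl methyl ether (MOMCl), COCCl
Why: Exhaustive MOM alkylation of phenol and acid followed by saponification of the labile MOM ester leaves only the phenolic MOM ether, which keeps the ring B hydroxyl from adding to the aryne.

**Step 8**
Reactants: 14 7-methoxy-2,2-dimethyl-8-(3-methylbut-2-enyl)-6-(trimethylsilyl)-2H-chromen-5-yl trifluoromethanesulfonate; 17 2-[4-(methoxymethoxy)phenyl]acetic acid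
Product: 19 1-[5-hydroxy-7-methoxy-2,2-dimethyl-8-(3-methylbut-2-enyl)-2H-chromen-6-yl]-2-[4-(methoxymethoxy)phenyl]ethan-1-one, via 5,6-aryne 18 (not isolated)
Conditions: CsF (5 equiv), 17 (2 equiv), THF, 110 °C, sealed tube
Reagents that add atoms: none
Why: Fluoride attacks the C6 silicon of 14 and the C5 triflate leaves, giving aryne 18; the cesium carboxylate formed from 17 and CsF adds through oxygen at C5, and the resulting C6 aryl anion attacks the neighbouring ester carbonyl through a four-membered tetrahedral intermediate that opens to the C5 phenoxide and the C6 ketone (a 1,3 O-to-C acyl shift, as in an anionic Fries rearrangement). The closest known reaction type is the fluoride-induced insertion of arynes into the C–O bond of carboxylic acids, which gives ortho-hydroxyaryl ketones from aromatic and aliphatic acids. No ring is closed and no stereocentre is formed. The selectivity needed is oxygen attack at C5 and not at C6: the C7 methoxyl on the carbon next to C6 is inductively withdrawing and distorts the aryne as in 3-methoxybenzyne, so the nucleophile enters at the remote carbon C5 and the negative charge develops at C6 beside the methoxyl. Acyl transfer must also outrun protonation of the C6 anion, which the aprotic solvent, the absence of any acid other than 17 and the high temperature should favour, while the excess of 17 keeps the product phenoxide from competing for the aryne.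

**Step 9**
Reactants: 19 1-[5-hydroxy-7-methoxy-2,2-dimethyl-8-(3-methylbut-2-enyl)-2H-chromen-6-yl]-2-[4-(methoxymethoxy)phenyl]ethan-1-one
Product: 20 1-[5-hydroxy-7-methoxy-2,2-dimethyl-8-(3-methylbut-2-enyl)-2H-chromen-6-yl]-2-(4-hydroxyphenyl)ethan-1-one
Conditions: HCl (0.5 M in MeOH), rt
Reagents that add atoms: none
Why: Acid-catalysed acetal cleavage (transacetalization to methanol) frees the ring B phenol; the C8 prenyl group has no free ortho hydroxyl, so acid-induced chroman formation is not possible, and the C5 hydroxyl stays hydrogen-bonded to the ketone.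

**Compound list**
1 | 5-methoxyresorcinol (5-methoxybenzene-1,3-diol) | COc1cc(O)cc(O)c1 | starting material
2 | 3-methylbut-2-enal | CC(C)=CC=O | starting material
3 | (2Z)-3-hydroxy-5-methoxy-2-(3-methylbut-2-en-1-ylidene)cyclohexa-3,5-dien-1-one (ortho-quinone methide dienone) | O=C1C=C(OC)C=C(O)/C1=C/C=C(C)C | intermediate
4 | 7-methoxy-2,2-dimethyl-2H-chromen-5-ol | COc1cc(O)c2C=CC(C)(C)Oc2c1 | intermediate
5 | 7-methoxy-5-(methoxymethoxy)-2,2-dimethyl-2H-chromene | COCOc1cc(OC)cc2OC(C)(C)C=Cc12 | intermediate
6 | [7-methoxy-5-(methoxymethoxy)-2,2-dimethyl-2H-chromen-6-yl]lithium | COCOc1c([Li])c(OC)cc2OC(C)(C)C=Cc12 | intermediate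
7 | [7-methoxy-5-(methoxymethoxy)-2,2-dimethyl-2H-chromen-6-yl]trimethylsilane | COCOc1c([Si](C)(C)C)c(OC)cc2OC(C)(C)C=Cc12 | intermediate
8 | prenyl bromide (1-bromo-3-methylbut-2-ene) | CC(C)=CCBr | starting material
9 | [7-methoxy-5-(methoxymethoxy)-2,2-dimethyl-6-(trimethylsilyl)-2H-chromen-8-yl]lithium | COCOc1c([Si](C)(C)C)c(OC)c([Li])c2OC(C)(C)C=Cc12 | intermediate
10 | [7-methoxy-5-(methoxymethoxy)-2,2-dimethyl-6-(trimethylsilyl)-2H-chromen-8-yl]copper (monovalent copper) | COCOc1c([Si](C)(C)C)c(OC)c([Cu])c2OC(C)(C)C=Cc12 | intermediate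
11 | [7-methoxy-5-(methoxymethoxy)-2,2-dimethyl-8-(3-methylbut-2-enyl)-2H-chromen-6-yl]trimethylsilane | COCOc1c([Si](C)(C)C)c(OC)c(CC=C(C)C)c2OC(C)(C)C=Cc12 | intermediate
12 | trimethyl{[7-methoxy-2,2-dimethyl-8-(3-methylbut-2-enyl)-6-(trimethylsilyl)-2H-chromen-5-yl]oxy}silane | COc1c([Si](C)(C)C)c(O[Si](C)(C)C)c2C=CC(C)(C)Oc2c1CC=C(C)C | intermediate
13 | 7-methoxy-2,2-dimethyl-8-(3-methylbut-2-enyl)-6-(trimethylsilyl)-2H-chromen-5-ol | COc1c([Si](C)(C)C)c(O)c2C=CC(C)(C)Oc2c1CC=C(C)C | intermediate
14 | 7-methoxy-2,2-dimethyl-8-(3-methylbut-2-enyl)-6-(trimethylsilyl)-2H-chromen-5-yl trifluoromethanesulfonate | COc1c(CC=C(C)C)c2OC(C)(C)C=Cc2c(OS(=O)(=O)C(F)(F)F)c1[Si](C)(C)C | intermediate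
15 | 4-hydroxyphenylacetic acid | OC(=O)Cc1ccc(O)cc1 | starting material
16 | methoxymethyl 2-[4-(methoxymethoxy)phenyl]acetate | COCOC(=O)Cc1ccc(OCOC)cc1 | intermediate
17 | 2-[4-(methoxymethoxy)phenyl]acetic acid | COCOc1ccc(CC(=O)O)cc1 | intermediate
18 | 5,6-didehydro-7-methoxy-2,2-dimethyl-8-(3-methylbut-2-enyl)-2H-chromene (C5–C6 aryne) | COC1=C(CC=C(C)C)C2=C(C=CC(C)(C)O2)C#C1 | intermediate
19 | 1-[5-hydroxy-7-methoxy-2,2-dimethyl-8-(3-methylbut-2-enyl)-2H-chromen-6-yl]-2-[4-(methoxymethoxy)phenyl]ethan-1-one | COc1c(CC=C(C)C)c2OC(C)(C)C=Cc2c(O)c1C(=O)Cc1ccc(OCOC)cc1 | intermediate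
20 | 1-[5-hydroxy-7-methoxy-2,2-dimethyl-8-(3-methylbut-2-enyl)-2H-chromen-6-yl]-2-(4-hydroxyphenyl)ethan-1-one | COc1c(CC=C(C)C)c2c(c(O)c1C(=O)Cc1ccc(O)cc1)C=CC(C)(C)O2 | target

**Step count.** Total: 9 steps. Longest linear sequence: 8 steps (steps 1–6, 8 and 9); step 7 is a one-step side branch.

**Steps most likely to fail**

Step 8. The C6 aryl anion may be protonated (by the hydrogen fluoride released from the acid, or by the acidic benzylic CH2 of the transient ester) before it captures the acyl group. The sequence would then stop at O-arylation, and the product phenoxide may also be arylated by a second aryne. The fallback gives up the aryne and forms the C6–carbonyl bond by directed metalation; it sets out from 11 and returns at 20. Fluoride protodesilylation (TBAF trihydrate, DMF, 80 °C), which is feasible because the C6 carbanion is flanked by two oxygens, should give 7-methoxy-5-(methoxymethoxy)-2,2-dimethyl-8-(3-methylbut-2-enyl)-2H-chromene F1. n-BuLi in THF at 0 °C should remove the only ring hydrogen, C6–H between OMOM and OMe, to give [7-methoxy-5-(methoxymethoxy)-2,2-dimethyl-8-(3-methylbut-2-enyl)-2H-chromen-6-yl]lithium F2. This is acylated at −78 °C with the Weinreb amide N-methoxy-N-methyl-2-[4-(methoxymethoxy)phenyl]acetamide F3, made from 17 with MeNHOMe·HCl, EDC·HCl and i-Pr2NEt. The product is 1-[7-methoxy-5-(methoxymethoxy)-2,2-dimethyl-8-(3-methylbut-2-enyl)-2H-chromen-6-yl]-2-[4-(methoxymethoxy)phenyl]ethan-1-one F4. HCl in MeOH at rt then removes both MOM ethers and delivers 20.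

Step 4. Metalation at the doubly flanked C8–H may be incomplete, and the allylic substitution may be slow or may partly take the SN2′ course at the dimethyl-substituted terminus, giving the branched 1,1-dimethylallyl isomer. The fallback separates C–C bond formation from the choice of alkene substitution; it sets out from 7 and returns at 11. The arylcopper 10, generated as in the route, is alkylated with allyl bromide, a small and symmetrical electrophile for which the two substitution modes give the same product. This should give [7-methoxy-5-(methoxymethoxy)-2,2-dimethyl-8-(prop-2-enyl)-2H-chromen-6-yl]trimethylsilane F5. Cross-metathesis with excess 2-methylbut-2-ene (second-generation Grubbs catalyst, CH2Cl2, 40 °C) then converts the allyl group into the prenyl group of 11. The hindered, cyclic chromene alkene should not take part.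

Step 1. Condensation may occur to a large extent at the carbon between a hydroxyl and the methoxyl, giving the 7-hydroxy-5-methoxy regioisomer, and a second chromenylation of 4 may also compete. The fallback fixes the regiochemistry through a symmetrical intermediate; it sets out from 1 and returns at 4. Double protection (NaH, MOMCl, DMF) gives 1-methoxy-3,5-bis(methoxymethoxy)benzene F6. n-BuLi in THF at 0 °C lithiates between the two OMOM groups to give [4-methoxy-2,6-bis(methoxymethoxy)phenyl]lithium F7. Addition to 2 at −78 °C gives racemic 1-[4-methoxy-2,6-bis(methoxymethoxy)phenyl]-3-methylbut-2-en-1-ol F8. HCl in MeOH removes both MOM groups and dehydrates the carbinol to dienone 3, which closes to 4. Because the two phenolic oxygens of F8 are equivalent, only one chromene can form, and the carbinol stereocentre is lost.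

**Further compounds**
F1 | step 8 | 7-methoxy-5-(methoxymethoxy)-2,2-dimethyl-8-(3-methylbut-2-enyl)-2H-chromene | COCOc1cc(OC)c(CC=C(C)C)c2OC(C)(C)C=Cc12
F2 | step 8 | [7-methoxy-5-(methoxymethoxy)-2,2-dimethyl-8-(3-methylbut-2-enyl)-2H-chromen-6-yl]lithium | COCOc1c([Li])c(OC)c(CC=C(C)C)c2OC(C)(C)C=Cc12
F3 | step 8 | N-methoxy-N-methyl-2-[4-(methoxymethoxy)phenyl]acetamide | COCOc1ccc(CC(=O)N(C)OC)cc1
F4 | step 8 | 1-[7-methoxy-5-(methoxymethoxy)-2,2-dimethyl-8-(3-methylbut-2-enyl)-2H-chromen-6-yl]-2-[4-(methoxymethoxy)phenyl]ethan-1-one | COCOc1c(C(=O)Cc3ccc(OCOC)cc3)c(OC)c(CC=C(C)C)c2OC(C)(C)C=Cc12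
F5 | step 4 | [7-methoxy-5-(methoxymethoxy)-2,2-dimethyl-8-(prop-2-enyl)-2H-chromen-6-yl]trimethylsilane | COCOc1c([Si](C)(C)C)c(OC)c(CC=C)c2OC(C)(C)C=Cc12
F6 | step 1 | 1-methoxy-3,5-bis(methoxymethoxy)benzene | COCOc1cc(OC)cc(OCOC)c1
F7 | step 1 | [4-methoxy-2,6-bis(methoxymethoxy)phenyl]lithium | COCOc1cc(OC)cc(OCOC)c1[Li]
F8 | step 1 | 1-[4-methoxy-2,6-bis(methoxymethoxy)phenyl]-3-methylbut-2-en-1-ol (racemic) | COCOc1cc(OC)cc(OCOC)c1C(O)C=C(C)C
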